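## Retrosynthetic overview

- **Feature the route rests on.** In the 5-hydroxyindole unit, N1 lies para to the C5 oxygen across the benzo ring, C2 bears only hydrogen, and C3 bears the central hexasubstituted benzene. Cutting N1–C2 and C3–C3a of its pyrrole ring gives a para-silyloxyphenylhydrazine and an arylacetaldehyde, whose CH2 becomes C3 and whose CHO becomes C2.
- **Aldehyde.** It comes from 1,2,4,5-tetramethoxybenzene by dibromination, a single Br/Li exchange, allylation and oxidative alkene cleavage. The second bromine is kept as the handle for the other indole.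
- **Second indole.** The aryl–C3′ bond is cut last (Suzuki–Miyaura) to a 1-TIPS-6-prenylindol-3-ylboronate made from 6-bromoindole. N-TIPS allows lithiation chemistry, steers the borylation to C3, and falls off together with O-TIPS.
- **Ring order.** The central benzene and the prenylindole nucleus are bought. The only ring built is the pyrrole ring of the 5-oxygenated indole. Biaryl coupling and one fluoride treatment follow.

Key step: step 6

Assumption: the target has no stereocentre, and rotation about both indolyl–aryl axes is taken as fast at room temperature, so no stereocontrol is planned.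

## Route

Step 1
Reactants: 1 1,2,4,5-tetramethoxybenzene
Product: 2 1,4-dibromo-2,3,5,6-tetramethoxybenzene
Conditions: NBS (2.1 equiv), dry MeCN, 0 °C to rt, dark
Reagents that add atoms: N-bromosuccinimide, O=C1CCC(=O)N1Br
Why: Electrophilic aromatic bromination, in which the two free ring positions are each flanked by two methoxy donors and are the only open sites, while neutral anhydrous NBS limits oxidative demethylation of the ring to a quinone.

Step 2
Reactants: 2 1,4-dibromo-2,3,5,6-tetramethoxybenzene
Product: 4 1-allyl-4-bromo-2,3,5,6-tetramethoxybenzene, via aryllithium 3 (not isolated)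
Conditions: n-BuLi (1.0 equiv), THF, −78 °C; CuBr·SMe2 (10 mol %), allyl bromide (1.3 equiv), −78 °C to rt
Reagents that add atoms: allyl bromide, C=CCBr
Why: Bromine–lithium exchange followed by copper-catalysed allylation, in which one equivalent of n-BuLi exchanges only one of the two equivalent bromines because a second carbanion on the same ring is disfavoured, and allyl bromide gives the same product by direct or allylic displacement.

Step 3
Reactants: 4 1-allyl-4-bromo-2,3,5,6-tetramethoxybenzene
Product: 6 2-(4-bromo-2,3,5,6-tetramethoxyphenyl)acetaldehyde, via diol 5 (not isolated)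
Conditions: OsO4 (2 mol %), NaIO4 (4 equiv), 2,6-lutidine (2 equiv), dioxane/H2O 3:1, rt; used promptly
Reagents that add atoms: osmium tetroxide, O=[Os](=O)(=O)=O (delivers the oxygen); sodium periodate, [Na+].[O-]I(=O)(=O)=O (restocks it)
Why: Lemieux–Johnson oxidation, in which OsO4 dihydroxylates the only alkene and NaIO4 cleaves the diol, so the very electron-rich arene is never exposed to ozone and 2,6-lutidine keeps the medium neutral for the enolisable arylacetaldehyde.

Step 4
Reactants: 7 4-aminophenol
Product: 8 4-(triisopropylsilyloxy)aniline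
Conditions: TIPSCl (1.1 equiv), imidazole (2.2 equiv), DMF, rt
Reagents that add atoms: triisopropylsilyl chloride, CC(C)[Si](Cl)(C(C)C)C(C)C
Why: Imidazole-promoted silylation of a phenol, in which the oxygen forms the strong Si–O bond and any N-silylated material is hydrolysed on aqueous work-up, so the aniline stays free.

Step 5
Reactants: 8 4-(triisopropylsilyloxy)aniline
Product: 11 [4-(triisopropylsilyloxy)phenyl]hydrazine, via diazonium chloride 9 (not isolated), via hydrazinium chloride 10 (not isolated)
Conditions: NaNO2 (1.05 equiv), 6 M HCl/MeCN, −5 °C; SnCl2·2H2O (2.5 equiv), conc. HCl, −5 to 0 °C; cold 2 M NaOH/Et2O work-up under Ar; used at once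
Reagents that add atoms: sodium nitrite, [Na+].[O-]N=O
Why: Diazotisation and SnCl2 reduction, the classical arylhydrazine synthesis used for para-alkoxyphenylhydrazines, with the hindered aryl TIPS ether being among the most acid-stable silyl ethers and therefore expected to outlast short contact with cold HCl and cold dilute NaOH.

Step 6
Reactants: 6 2-(4-bromo-2,3,5,6-tetramethoxyphenyl)acetaldehyde; 11 [4-(triisopropylsilyloxy)phenyl]hydrazine (1.1 equiv)
Product: 13 3-(4-bromo-2,3,5,6-tetramethoxyphenyl)-5-(triisopropylsilyloxy)-1H-indole, via hydrazone 12 (not isolated)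
Conditions: degassed AcOH, rt, 30 min; then ZnCl2 (2 equiv), 65 °C, Ar
Reagents that add atoms: none
Why: Condensation gives hydrazone 12, and ZnCl2 promotes its tautomerisation to the ene-hydrazine, whose [3,3]-sigmatropic rearrangement cleaves N–N and joins the former CH2 carbon to a ring carbon ortho to nitrogen (C3–C3a). Rearomatisation frees the aniline nitrogen, which adds to the C2 iminium carbon in a 5-exo-trig closure (N1–C2), and loss of ammonia from the 2-aminoindoline aromatises the new pyrrole ring. This is the Fischer indole synthesis in its established form for 3-arylindoles from arylacetaldehyde arylhydrazones. No stereocentre is created. Regiochemistry is secured by the substrates, since the two positions ortho to nitrogen in the para-substituted hydrazine are equivalent (oxygen must end at C5) and the aldehyde has a single enolisable carbon (aryl at C3, hydrogen at C2). The step also needs retention of C–Br, the four methyl ethers and O–TIPS without an acid-induced shift of the aryl group from C3 to C2, which is served by the para oxygen donor accelerating the rearrangement so that a weak acid and moderate heat suffice, and by the two ortho methoxy groups twisting the aryl ring out of conjugation and so restraining heterolytic N–N cleavage.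

Step 7
Reactants: 14 6-bromoindole
Product: 16 6-bromo-1-(triisopropylsilyl)indole, via sodium indolide 15 (not isolated)
Conditions: NaH (1.2 equiv), THF, 0 °C; TIPSCl (1.1 equiv), 0 °C to rt
Reagents that add atoms: triisopropylsilyl chloride, CC(C)[Si](Cl)(C(C)C)C(C)C
Why: N-silylation of the sodium indolide, in which the hard silicon electrophile reacts at nitrogen and the bulky group later shields C2 and C7 and is removable with fluoride.

Step 8
Reactants: 16 6-bromo-1-(triisopropylsilyl)indole
Product: 18 6-(3-methylbut-2-enyl)-1-(triisopropylsilyl)indole, via aryllithium 17 (not isolated)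
Conditions: t-BuLi (2.1 equiv), Et2O, −78 °C; CuBr·SMe2 (10 mol %), prenyl bromide (1.3 equiv), −78 to 0 °C
Reagents that add atoms: prenyl bromide, CC(C)=CCBr
Why: Bromine–lithium exchange outruns any deprotonation (C2 is shielded by N-TIPS), and copper-catalysed SN2 displacement at the unhindered primary carbon of prenyl bromide should deliver the linear prenyl group rather than the reverse-prenyl isomer.

Step 9
Reactants: 18 6-(3-methylbut-2-enyl)-1-(triisopropylsilyl)indole
Product: 19 6-(3-methylbut-2-enyl)-3-(4,4,5,5-tetramethyl-1,3,2-dioxaborolan-2-yl)-1-(triisopropylsilyl)indole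
Conditions: [Ir(OMe)(cod)]2 (1.5 mol %), 4,4′-di-tert-butyl-2,2′-bipyridine (3 mol %), B2pin2 (1.0 equiv), hexane, 60 °C
Reagents that add atoms: bis(pinacolato)diboron, CC1(C)OB(OC1(C)C)B1OC(C)(C)C(C)(C)O1
Why: Iridium-catalysed aromatic C–H borylation is sterically governed and is known to take N-TIPS indoles at C3, and here TIPS blocks C2 and C7 and the prenyl group blocks C5 and C7, while the trisubstituted alkene is a poor partner for the iridium boryl species.

Step 10
Reactants: 13 3-(4-bromo-2,3,5,6-tetramethoxyphenyl)-5-(triisopropylsilyloxy)-1H-indole; 19 6-(3-methylbut-2-enyl)-3-(4,4,5,5-tetramethyl-1,3,2-dioxaborolan-2-yl)-1-(triisopropylsilyl)indole (1.5 equiv)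
Product: 20 3-{2,3,5,6-tetramethoxy-4-[6-(3-methylbut-2-enyl)-1-(triisopropylsilyl)indol-3-yl]phenyl}-5-(triisopropylsilyloxy)-1H-indole
Conditions: Pd(OAc)2 (5 mol %), SPhos (10 mol %), K3PO4 (3 equiv), toluene/H2O 10:1, 90 °C, Ar
Reagents that add atoms: none
Why: Suzuki–Miyaura coupling, in which SPhos-ligated zerovalent palladium is suited to insertion into electron-rich di-ortho-substituted aryl bromides and tolerates a free indole N–H, and the N-silyl group slows protodeboronation of the indol-3-ylboronate.

Step 11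
Reactants: 20 3-{2,3,5,6-tetramethoxy-4-[6-(3-methylbut-2-enyl)-1-(triisopropylsilyl)indol-3-yl]phenyl}-5-(triisopropylsilyloxy)-1H-indole
Product: 21 3-{2,3,5,6-tetramethoxy-4-[6-(3-methylbut-2-enyl)-1H-indol-3-yl]phenyl}-1H-indol-5-ol (target)
Conditions: TBAF (3 equiv), AcOH (3 equiv), THF, 0 °C to rt, Ar
Reagents that add atoms: none
Why: Fluoride-induced desilylation, driven by the strong Si–F bond, cleaves the aryl O–Si and the indole N–Si bonds in one operation, and the acetic acid buffer keeps the oxidation-prone 5-hydroxyindole protonated while the methyl ethers and the prenyl alkene are untouched.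

## Compound list

1 | 1,2,4,5-tetramethoxybenzene | COc1cc(OC)c(OC)cc1OC | starting material
2 | 1,4-dibromo-2,3,5,6-tetramethoxybenzene | COc1c(OC)c(Br)c(OC)c(OC)c1Br | intermediate
3 | (4-bromo-2,3,5,6-tetramethoxyphenyl)lithium | [Li]c1c(OC)c(OC)c(Br)c(OC)c1OC | intermediate
4 | 1-allyl-4-bromo-2,3,5,6-tetramethoxybenzene | C=CCc1c(OC)c(OC)c(Br)c(OC)c1OC | intermediate
5 | 3-(4-bromo-2,3,5,6-tetramethoxyphenyl)propane-1,2-diol (racemic) | OCC(O)Cc1c(OC)c(OC)c(Br)c(OC)c1OC | intermediate
6 | 2-(4-bromo-2,3,5,6-tetramethoxyphenyl)acetaldehyde | O=CCc1c(OC)c(OC)c(Br)c(OC)c1OC | intermediate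
7 | 4-aminophenol | Nc1ccc(O)cc1 | starting material
8 | 4-(triisopropylsilyloxy)aniline | Nc1ccc(O[Si](C(C)C)(C(C)C)C(C)C)cc1 | intermediate
9 | 4-(triisopropylsilyloxy)benzenediazonium chloride | N#[N+]c1ccc(O[Si](C(C)C)(C(C)C)C(C)C)cc1.[Cl-] | intermediate
10 | [4-(triisopropylsilyloxy)phenyl]hydrazinium chloride | [Cl-].[NH3+]Nc1ccc(O[Si](C(C)C)(C(C)C)C(C)C)cc1 | intermediate
11 | [4-(triisopropylsilyloxy)phenyl]hydrazine | NNc1ccc(O[Si](C(C)C)(C(C)C)C(C)C)cc1 | intermediate
12 | (E)-2-(4-bromo-2,3,5,6-tetramethoxyphenyl)acetaldehyde 4-(triisopropylsilyloxy)phenylhydrazone | COc1c(OC)c(C/C=N/Nc2ccc(O[Si](C(C)C)(C(C)C)C(C)C)cc2)c(OC)c(OC)c1Br | intermediate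
13 | 3-(4-bromo-2,3,5,6-tetramethoxyphenyl)-5-(triisopropylsilyloxy)-1H-indole | COc1c(OC)c(-c2c[nH]c3ccc(O[Si](C(C)C)(C(C)C)C(C)C)cc23)c(OC)c(OC)c1Br | intermediate
14 | 6-bromoindole | Brc1ccc2cc[nH]c2c1 | starting material
15 | sodium 6-bromoindol-1-ide | [Na+].Brc1ccc2cc[n-]c2c1 | intermediate
16 | 6-bromo-1-(triisopropylsilyl)indole | Brc1ccc2ccn([Si](C(C)C)(C(C)C)C(C)C)c2c1 | intermediate
17 | [1-(triisopropylsilyl)indol-6-yl]lithium | [Li]c1ccc2ccn([Si](C(C)C)(C(C)C)C(C)C)c2c1 | intermediate
18 | 6-(3-methylbut-2-enyl)-1-(triisopropylsilyl)indole | CC(C)=CCc1ccc2ccn([Si](C(C)C)(C(C)C)C(C)C)c2c1 | intermediate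
19 | 6-(3-methylbut-2-enyl)-3-(4,4,5,5-tetramethyl-1,3,2-dioxaborolan-2-yl)-1-(triisopropylsilyl)indole | CC(C)=CCc1ccc2c(B3OC(C)(C)C(C)(C)O3)cn([Si](C(C)C)(C(C)C)C(C)C)c2c1 | intermediate
20 | 3-{2,3,5,6-tetramethoxy-4-[6-(3-methylbut-2-enyl)-1-(triisopropylsilyl)indol-3-yl]phenyl}-5-(triisopropylsilyloxy)-1H-indole | COc1c(OC)c(-c2c[nH]c3ccc(O[Si](C(C)C)(C(C)C)C(C)C)cc23)c(OC)c(OC)c1-c1cn([Si](C(C)C)(C(C)C)C(C)C)c2cc(CC=C(C)C)ccc12 | intermediate
21 | 3-{2,3,5,6-tetramethoxy-4-[6-(3-methylbut-2-enyl)-1H-indol-3-yl]phenyl}-1H-indol-5-ol | COc1c(OC)c(-c2c[nH]c3ccc(O)cc23)c(OC)c(OC)c1-c1c[nH]c2cc(CC=C(C)C)ccc12 | target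

## Step count and risks

Total step count: 11.
Longest linear sequence: 6 (steps 1, 2, 3, 6, 10, 11).

**Step 6 (Fischer indolisation).**
- What may go wrong:
  - self-condensation of the arylacetaldehyde before it is captured as the hydrazone;
  - heterolytic N–N cleavage of the electron-rich ene-hydrazine in place of the [3,3] shift;
  - acid-induced migration of the aryl group from C3 to C2;
  - loss of the silyl ether.
- The fallback attaches an intact indole by cross-coupling. It sets out from 2 and comes back to the route at 21.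
- Commercial 5-hydroxyindole is bis-silylated (NaH, TIPSCl, THF) to 1-(triisopropylsilyl)-5-(triisopropylsilyloxy)indole F1.
- F1 is borylated under the conditions of step 9 to 3-(4,4,5,5-tetramethyl-1,3,2-dioxaborolan-2-yl)-1-(triisopropylsilyl)-5-(triisopropylsilyloxy)indole F2.
- F2 is coupled with an excess of 2 (Pd(OAc)2, SPhos, K3PO4) to 3-(4-bromo-2,3,5,6-tetramethoxyphenyl)-1-(triisopropylsilyl)-5-(triisopropylsilyloxy)indole F3.
- A second Suzuki–Miyaura coupling with 19 gives 3-{2,3,5,6-tetramethoxy-4-[6-(3-methylbut-2-enyl)-1-(triisopropylsilyl)indol-3-yl]phenyl}-1-(triisopropylsilyl)-5-(triisopropylsilyloxy)indole F4.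
- TBAF/AcOH as in step 11 then gives 21.

**Step 10 (Suzuki–Miyaura coupling).**
- What may go wrong: slow oxidative addition into the hindered, electron-rich C–Br bond, which leaves time for protodeboronation and N-desilylation of the indolylboronate.
- The fallback reverses the polarity (Negishi coupling). It sets out from 13, with its partner made from 18, and comes back at 20.
- Compound 18 is iodinated at C3 (NIS, THF, −78 °C) to 3-iodo-6-(3-methylbut-2-enyl)-1-(triisopropylsilyl)indole F5.
- Compound 13 is treated with t-BuLi (3.1 equiv, THF, −78 °C), which removes N–H and exchanges the bromine, to give 1-lithio-3-(4-lithio-2,3,5,6-tetramethoxyphenyl)-5-(triisopropylsilyloxy)indole F6.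
- ZnCl2 converts F6 into {4-[1-lithio-5-(triisopropylsilyloxy)indol-3-yl]-2,3,5,6-tetramethoxyphenyl}zinc chloride F7.
- Coupling of F7 with F5 (Pd2(dba)3, RuPhos, THF, 60 °C) gives the N-lithio derivative of 20 F8, which is protonated to 20 on aqueous work-up.

**Step 9 (C–H borylation).**
- What may go wrong: hydroboration or isomerisation of the prenyl alkene by pinacolborane and iridium hydrides, or competing borylation in the benzo ring.
- The fallback uses halogenation and metalation. It sets out from 18 and comes back at 19.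
- NBS (THF, −78 °C, dark) attacks the far more nucleophilic indole C3 to give 3-bromo-6-(3-methylbut-2-enyl)-1-(triisopropylsilyl)indole F9.
- t-BuLi (2 equiv, THF, −78 °C) gives [6-(3-methylbut-2-enyl)-1-(triisopropylsilyl)indol-3-yl]lithium F10, which the bulky silyl group holds at C3.
- 2-Isopropoxy-4,4,5,5-tetramethyl-1,3,2-dioxaborolane traps F10 as 19.

## Further compounds

F1 | step 6 | 1-(triisopropylsilyl)-5-(triisopropylsilyloxy)indole | c1cn([Si](C(C)C)(C(C)C)C(C)C)c2ccc(O[Si](C(C)C)(C(C)C)C(C)C)cc12
F2 | step 6 | 3-(4,4,5,5-tetramethyl-1,3,2-dioxaborolan-2-yl)-1-(triisopropylsilyl)-5-(triisopropylsilyloxy)indole | CC1(C)OB(OC1(C)C)c1cn([Si](C(C)C)(C(C)C)C(C)C)c2ccc(O[Si](C(C)C)(C(C)C)C(C)C)cc12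
F3 | step 6 | 3-(4-bromo-2,3,5,6-tetramethoxyphenyl)-1-(triisopropylsilyl)-5-(triisopropylsilyloxy)indole | COc1c(OC)c(-c2cn([Si](C(C)C)(C(C)C)C(C)C)c3ccc(O[Si](C(C)C)(C(C)C)C(C)C)cc23)c(OC)c(OC)c1Br
F4 | step 6 | 3-{2,3,5,6-tetramethoxy-4-[6-(3-methylbut-2-enyl)-1-(triisopropylsilyl)indol-3-yl]phenyl}-1-(triisopropylsilyl)-5-(triisopropylsilyloxy)indole | COc1c(OC)c(-c2cn([Si](C(C)C)(C(C)C)C(C)C)c3ccc(O[Si](C(C)C)(C(C)C)C(C)C)cc23)c(OC)c(OC)c1-c1cn([Si](C(C)C)(C(C)C)C(C)C)c2cc(CC=C(C)C)ccc12
F5 | step 10 | 3-iodo-6-(3-methylbut-2-enyl)-1-(triisopropylsilyl)indole | CC(C)=CCc1ccc2c(I)cn([Si](C(C)C)(C(C)C)C(C)C)c2c1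
F6 | step 10 | 1-lithio-3-(4-lithio-2,3,5,6-tetramethoxyphenyl)-5-(triisopropylsilyloxy)indole | [Li]c1c(OC)c(OC)c(-c2cn([Li])c3ccc(O[Si](C(C)C)(C(C)C)C(C)C)cc23)c(OC)c1OC
F7 | step 10 | {4-[1-lithio-5-(triisopropylsilyloxy)indol-3-yl]-2,3,5,6-tetramethoxyphenyl}zinc chloride | Cl[Zn]c1c(OC)c(OC)c(-c2cn([Li])c3ccc(O[Si](C(C)C)(C(C)C)C(C)C)cc23)c(OC)c1OC
F8 | step 10 | N-lithio derivative of 20 | COc1c(OC)c(-c2cn([Li])c3ccc(O[Si](C(C)C)(C(C)C)C(C)C)cc23)c(OC)c(OC)c1-c1cn([Si](C(C)C)(C(C)C)C(C)C)c2cc(CC=C(C)C)ccc12
F9 | step 9 | 3-bromo-6-(3-methylbut-2-enyl)-1-(triisopropylsilyl)indole | CC(C)=CCc1ccc2c(Br)cn([Si](C(C)C)(C(C)C)C(C)C)c2c1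
F10 | step 9 | [6-(3-methylbut-2-enyl)-1-(triisopropylsilyl)indol-3-yl]lithium | [Li]c1cn([Si](C(C)C)(C(C)C)C(C)C)c2cc(CC=C(C)C)ccc12
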